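**Retrosynthetic overview**

1. The last bond is a C(sp3)–C(sp2) Negishi coupling between alkenyl iodide 16 (carbocycle part) and the zinc reagent of iodide 26 (butenolide part). Both E-trisubstituted olefins come from syn-carboalumination of terminal alkynes, and the butenolide ring is bought as 4-bromofuran-2(5H)-one and attached in step 11, not formed.
2. The ring olefin C(CH3)=CH comes from cyclohexenone 10 by 1,4-reduction, enolate triflation and iron-catalysed methylation. The quaternary carbon comes from α'-methylation of dienolate 9 anti to the neighbouring ring methyl, a 1,2-relay from the CH(CH3) centre.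
3. The cyclohexene is the only ring that is formed, and it is formed first (step 1). Its bond between the future vinylic CH and the adjacent ring CH2 is disconnected as an aldol condensation, and its bond between the quaternary carbon and CH(CH3) as a Michael addition of allyl acetoacetate to crotonaldehyde.
4. Enabling feature: in the cyclohexene the methyl-bearing sp2 carbon and the allylic ring CH2 are 1,5-related through the quaternary carbon and the CH(CH3) carbon. The unit C(CH3)=CH–CH2 is therefore a masked cyclohex-2-enone (C=O at the methyl-bearing carbon, C=C between the vinylic CH and that CH2), in which the vinylic CH is the α-carbon of a methyl ketone, the CH2 an aldehyde carbon and CH(CH3) the β-carbon of an enal.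

Key step: step 1

Remark: in 3, 4, 5, 7 and 8 the carbon that later becomes the quaternary centre (and the carbinol carbon of 4) is not controlled and is drawn without descriptor; it is planarised in step 4, so step 1 only has to set the CH(CH3) centre.

**Route**

Step 1
Reactants: 1 allyl acetoacetate (prop-2-en-1-yl 3-oxobutanoate); 2 (E)-crotonaldehyde
Product: 5 prop-2-en-1-yl (6R)-6-methyl-2-oxocyclohex-3-ene-1-carboxylate, via Michael adduct 3 (not isolated), via aldol adduct 4 (not isolated)
Conditions: (S)-2-{bis[3,5-bis(trifluoromethyl)phenyl][(trimethylsilyl)oxy]methyl}pyrrolidine (10 mol%), PhCO2H (10 mol%), toluene, rt; then p-TsOH·H2O (20 mol%), 60 °C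
Reagents that add atoms: none
Why: The secondary amine condenses with 2 to an E-configured iminium ion whose face syn to the diaryl(silyloxy)methyl group is blocked, so the enol of 1 adds to the open Re face of the β-carbon (Michael addition) and the new CH(CH3) stereocentre is set as R under catalyst control; hydrolysis releases keto aldehyde 3. On acidification the enol of the methyl ketone attacks the aldehyde carbon in a 6-(enolendo)-exo-trig aldol closure, which forms the ring bond between the future vinylic CH and its CH2 neighbour (giving 4), and dehydration then gives the conjugated enone 5. The closest known reaction type is the diarylprolinol silyl ether-catalysed Michael addition of β-keto esters to enals followed by acid-promoted aldol condensation to 5-substituted cyclohex-2-enones (an organocatalytic Robinson-type annulation). The step needs chemoselectivity in the closure, and the substrate secures it: only the ketone methyl group can reach the aldehyde through a six-membered transition state (every other enolisable carbon would close a four-membered ring), and water can only be lost towards the ketone. The ester-bearing ring carbon is left uncontrolled on purpose, and an allyl ester is used because it survives the acid and is removed later under neutral conditions.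

Step 2
Reactants: 5 prop-2-en-1-yl (6R)-6-methyl-2-oxocyclohex-3-ene-1-carboxylate; 6 (4-bromobut-1-yn-1-yl)trimethylsilane
Product: 7 prop-2-en-1-yl (6R)-6-methyl-2-oxo-1-[4-(trimethylsilyl)but-3-yn-1-yl]cyclohex-3-ene-1-carboxylate
Conditions: Cs2CO3, NaI (cat.), DMF, rt to 40 °C, argon
Reagents that add atoms: none
Why: The doubly stabilised enolate of the β-keto ester is C-alkylated by the primary halide (iodide formed in situ, Finkelstein exchange) in an SN2 enolate alkylation; the configuration of the new fully substituted carbon does not matter.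

Step 3
Reactants: 7 prop-2-en-1-yl (6R)-6-methyl-2-oxo-1-[4-(trimethylsilyl)but-3-yn-1-yl]cyclohex-3-ene-1-carboxylate
Product: 8 (5R)-5-methyl-6-[4-(trimethylsilyl)but-3-yn-1-yl]cyclohex-2-en-1-one
Conditions: Pd(OAc)2 (5 mol%), PPh3 (20 mol%), HCO2H, Et3N, THF, rt
Reagents that add atoms: none
Why: Palladium-catalysed deallylation–decarboxylation: zerovalent palladium ionises the allyl ester to a π-allylpalladium carboxylate, formate reduces the allyl ligand to propene, and the β-keto carboxylate loses CO2 and is protonated; enone, silylalkyne and the CH(CH3) centre are untouched.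

Step 4
Reactants: 8 (5R)-5-methyl-6-[4-(trimethylsilyl)but-3-yn-1-yl]cyclohex-2-en-1-one
Product: 10 (5R,6R)-5,6-dimethyl-6-[4-(trimethylsilyl)but-3-yn-1-yl]cyclohex-2-en-1-one, via lithium dienolate 9 (not isolated)
Conditions: LiN(i-Pr)2, THF, −78 °C; then MeI, DMPU, −78 to −20 °C
Reagents that add atoms: iodomethane (CI)
Why: Kinetic α'-deprotonation gives the cross-conjugated dienolate 9, in which the adjacent ring methyl sits pseudoaxial to avoid allylic strain with the side chain; MeI therefore attacks the opposite face (enolate alkylation, 1,2-induction, as in α',α'-dialkylation of 5-substituted cyclohexenones), which places the new methyl trans to the ring methyl and sets the quaternary centre as R.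

Step 5
Reactants: 10 (5R,6R)-5,6-dimethyl-6-[4-(trimethylsilyl)but-3-yn-1-yl]cyclohex-2-en-1-one
Product: 12 (5R,6R)-5,6-dimethyl-6-[4-(trimethylsilyl)but-3-yn-1-yl]cyclohex-1-en-1-yl trifluoromethanesulfonate, via lithium enolate 11 (not isolated)
Conditions: LiBH(s-Bu)3, THF, −78 °C; then PhNTf2, −78 °C to rt
Reagents that add atoms: N-phenylbis(trifluoromethanesulfonimide) (O=S(=O)(N(c1ccccc1)S(=O)(=O)C(F)(F)F)C(F)(F)F)
Why: The bulky hydride adds 1,4 to the β-unsubstituted enone (1,2-attack is blocked by the neighbouring quaternary carbon), and the regiodefined enolate is O-sulfonylated in situ (conjugate reduction with enolate triflation), which fixes the later ring olefin between the carbonyl carbon and the former α-carbon.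

Step 6
Reactants: 12 (5R,6R)-5,6-dimethyl-6-[4-(trimethylsilyl)but-3-yn-1-yl]cyclohex-1-en-1-yl trifluoromethanesulfonate
Product: 13 trimethyl{4-[(1R,6R)-1,2,6-trimethylcyclohex-2-en-1-yl]but-1-yn-1-yl}silane
Conditions: MeMgBr, Fe(acac)3 (5 mol%), THF/NMP, −30 to 0 °C
Reagents that add atoms: methylmagnesium bromide (C[Mg]Br)
Why: Iron-catalysed Kumada-type cross-coupling of an alkenyl triflate with a Grignard reagent that has no β-hydrogen replaces triflate by methyl without moving the double bond, so the trisubstituted ring olefin is obtained as a single regioisomer.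

Step 7
Reactants: 13 trimethyl{4-[(1R,6R)-1,2,6-trimethylcyclohex-2-en-1-yl]but-1-yn-1-yl}silane
Product: 14 (5R,6R)-6-(but-3-yn-1-yl)-1,5,6-trimethylcyclohex-1-ene
Conditions: K2CO3 (cat.), MeOH, rt
Reagents that add atoms: none
Why: Methoxide-catalysed protodesilylation cleaves only the C(sp)–Si bond and frees the terminal alkyne.

Step 8
Reactants: 14 (5R,6R)-6-(but-3-yn-1-yl)-1,5,6-trimethylcyclohex-1-ene
Product: 16 (5R,6R)-6-[(3E)-4-iodo-3-methylbut-3-en-1-yl]-1,5,6-trimethylcyclohex-1-ene, via alkenylalane 15 (not isolated)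
Conditions: Me3Al, Cp2ZrCl2 (25 mol%), CH2Cl2, 0 °C to rt; then I2, THF, −30 to 0 °C
Reagents that add atoms: trimethylaluminium (C[Al](C)C); iodine (II)
Why: Zirconium-catalysed carboalumination (Negishi) adds methyl and aluminium syn across the terminal alkyne with aluminium at the terminal carbon, and iodinolysis with retention gives the E-alkenyl iodide; the trisubstituted ring olefin does not react.

Step 9
Reactants: 17 tert-butyl(but-3-yn-1-yloxy)dimethylsilane
Product: 20 (3E)-6-{[tert-butyl(dimethyl)silyl]oxy}-4-methylhex-3-en-1-ol, via alkenylalane 18 (not isolated), via lithium alanate 19 (not isolated)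
Conditions: Me3Al, Cp2ZrCl2 (25 mol%), CH2Cl2, rt; evaporation; n-BuLi, hexane/THF, −78 to 0 °C; oxirane, 0 °C to rt; aqueous work-up
Reagents that add atoms: trimethylaluminium (C[Al](C)C); oxirane (C1CO1)
Why: The same syn-carboalumination sets the E-olefin, and the more nucleophilic alanate formed with n-BuLi transfers its alkenyl group to oxirane with retention of geometry (epoxide opening by an alkenylalanate).

Step 10
Reactants: 20 (3E)-6-{[tert-butyl(dimethyl)silyl]oxy}-4-methylhex-3-en-1-ol
Product: 21 tert-butyl{[(3E)-6-iodo-3-methylhex-3-en-1-yl]oxy}dimethylsilane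
Conditions: I2, PPh3, imidazole, CH2Cl2, 0 °C
Reagents that add atoms: iodine (II)
Why: Appel-type iodination converts the primary alcohol by SN2 displacement of its alkoxyphosphonium ion; silyl ether and olefin are inert.

Step 11
Reactants: 21 tert-butyl{[(3E)-6-iodo-3-methylhex-3-en-1-yl]oxy}dimethylsilane; 22 4-bromofuran-2(5H)-one
Product: 24 4-[(3E)-6-{[tert-butyl(dimethyl)silyl]oxy}-4-methylhex-3-en-1-yl]furan-2(5H)-one, via alkylzinc iodide 23 (not isolated)
Conditions: Zn dust, LiCl, THF, 40 °C; then 22, Pd(PPh3)4 (5 mol%), THF, rt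
Reagents that add atoms: none
Why: LiCl-promoted zinc insertion gives a primary alkylzinc iodide that tolerates the silyl ether, and Negishi coupling at the vinylogous acyl bromide of 22 forms the bond between the butenolide β-carbon and the side chain.

Step 12
Reactants: 24 4-[(3E)-6-{[tert-butyl(dimethyl)silyl]oxy}-4-methylhex-3-en-1-yl]furan-2(5H)-one
Product: 25 4-[(3E)-6-hydroxy-4-methylhex-3-en-1-yl]furan-2(5H)-one
Conditions: HF·pyridine, THF, 0 °C to rt
Reagents that add atoms: none
Why: Fluoride cleaves the Si–O bond under non-basic conditions (desilylation), which spares the base-sensitive butenolide.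

Step 13
Reactants: 25 4-[(3E)-6-hydroxy-4-methylhex-3-en-1-yl]furan-2(5H)-one
Product: 26 4-[(3E)-6-iodo-4-methylhex-3-en-1-yl]furan-2(5H)-one
Conditions: I2, PPh3, imidazole, CH2Cl2, 0 °C
Reagents that add atoms: iodine (II)
Why: Appel-type iodination of the primary alcohol under neutral conditions; the lactone and the olefin are not touched.

Step 14
Reactants: 26 4-[(3E)-6-iodo-4-methylhex-3-en-1-yl]furan-2(5H)-one; 16 (5R,6R)-6-[(3E)-4-iodo-3-methylbut-3-en-1-yl]-1,5,6-trimethylcyclohex-1-ene
Product: 28 4-{(3E,7E)-4,8-dimethyl-10-[(1R,6R)-1,2,6-trimethylcyclohex-2-en-1-yl]deca-3,7-dien-1-yl}furan-2(5H)-one, via alkylzinc iodide 27 (not isolated)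
Conditions: 26, Zn dust, LiCl, THF, 40 °C; then 16, PdCl2(dppf) (5 mol%), THF/NMP, rt to 40 °C
Reagents that add atoms: none
Why: Negishi coupling: the alkylzinc iodide, formed by an insertion that tolerates the lactone, transmetalates to the alkenylpalladium iodide from 16, and reductive elimination joins C(sp3) to C(sp2) with retention of the E geometry set in step 8.

**Compound list**

1 | allyl acetoacetate (prop-2-en-1-yl 3-oxobutanoate) | CC(=O)CC(=O)OCC=C | starting material
2 | (E)-crotonaldehyde ((2E)-but-2-enal) | C/C=C/C=O | starting material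
3 | prop-2-en-1-yl (3R)-2-acetyl-3-methyl-5-oxopentanoate (Michael adduct) | CC(=O)C(C(=O)OCC=C)[C@H](C)CC=O | intermediate (not isolated)
4 | prop-2-en-1-yl (6R)-4-hydroxy-6-methyl-2-oxocyclohexane-1-carboxylate (aldol adduct) | C[C@@H]1CC(O)CC(=O)C1C(=O)OCC=C | intermediate (not isolated)
5 | prop-2-en-1-yl (6R)-6-methyl-2-oxocyclohex-3-ene-1-carboxylate | C[C@@H]1CC=CC(=O)C1C(=O)OCC=C | intermediate
6 | (4-bromobut-1-yn-1-yl)trimethylsilane | C[Si](C)(C)C#CCCBr | starting material
7 | prop-2-en-1-yl (6R)-6-methyl-2-oxo-1-[4-(trimethylsilyl)but-3-yn-1-yl]cyclohex-3-ene-1-carboxylate | C[C@@H]1CC=CC(=O)C1(CCC#C[Si](C)(C)C)C(=O)OCC=C | intermediate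
8 | (5R)-5-methyl-6-[4-(trimethylsilyl)but-3-yn-1-yl]cyclohex-2-en-1-one | C[C@@H]1CC=CC(=O)C1CCC#C[Si](C)(C)C | intermediate
9 | lithium (3R)-3-methyl-2-[4-(trimethylsilyl)but-3-yn-1-yl]cyclohexa-1,5-dien-1-olate | [Li+].[O-]C1=C(CCC#C[Si](C)(C)C)[C@H](C)CC=C1 | intermediate (not isolated)
10 | (5R,6R)-5,6-dimethyl-6-[4-(trimethylsilyl)but-3-yn-1-yl]cyclohex-2-en-1-one | O=C1C=CC[C@@H](C)[C@@]1(C)CCC#C[Si](C)(C)C | intermediate
11 | lithium (5R,6R)-5,6-dimethyl-6-[4-(trimethylsilyl)but-3-yn-1-yl]cyclohex-1-en-1-olate | [Li+].[O-]C1=CCC[C@@H](C)[C@@]1(C)CCC#C[Si](C)(C)C | intermediate (not isolated)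
12 | (5R,6R)-5,6-dimethyl-6-[4-(trimethylsilyl)but-3-yn-1-yl]cyclohex-1-en-1-yl trifluoromethanesulfonate | O=S(=O)(OC1=CCC[C@@H](C)[C@@]1(C)CCC#C[Si](C)(C)C)C(F)(F)F | intermediate
13 | trimethyl{4-[(1R,6R)-1,2,6-trimethylcyclohex-2-en-1-yl]but-1-yn-1-yl}silane | CC1=CCC[C@@H](C)[C@@]1(C)CCC#C[Si](C)(C)C | intermediate
14 | (5R,6R)-6-(but-3-yn-1-yl)-1,5,6-trimethylcyclohex-1-ene | CC1=CCC[C@@H](C)[C@@]1(C)CCC#C | intermediate
15 | dimethyl{(1E)-2-methyl-4-[(1R,6R)-1,2,6-trimethylcyclohex-2-en-1-yl]but-1-en-1-yl}alumane | CC1=CCC[C@@H](C)[C@@]1(C)CC/C(C)=C/[Al](C)C | intermediate (not isolated)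
16 | (5R,6R)-6-[(3E)-4-iodo-3-methylbut-3-en-1-yl]-1,5,6-trimethylcyclohex-1-ene | CC1=CCC[C@@H](C)[C@@]1(C)CC/C(C)=C/I | intermediate
17 | tert-butyl(but-3-yn-1-yloxy)dimethylsilane | C#CCCO[Si](C)(C)C(C)(C)C | starting material
18 | [(1E)-4-{[tert-butyl(dimethyl)silyl]oxy}-2-methylbut-1-en-1-yl]dimethylalumane | CC(C)(C)[Si](C)(C)OCC/C(C)=C/[Al](C)C | intermediate (not isolated)
19 | lithium butyl[(1E)-4-{[tert-butyl(dimethyl)silyl]oxy}-2-methylbut-1-en-1-yl]dimethylaluminate | CC(C)(C)[Si](C)(C)OCC/C(C)=C/[Al-](C)(C)CCCC.[Li+] | intermediate (not isolated)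
20 | (3E)-6-{[tert-butyl(dimethyl)silyl]oxy}-4-methylhex-3-en-1-ol | CC(C)(C)[Si](C)(C)OCC/C(C)=C/CCO | intermediate
21 | tert-butyl{[(3E)-6-iodo-3-methylhex-3-en-1-yl]oxy}dimethylsilane | CC(C)(C)[Si](C)(C)OCC/C(C)=C/CCI | intermediate
22 | 4-bromofuran-2(5H)-one | BrC1=CC(=O)OC1 | starting material
23 | [(3E)-6-{[tert-butyl(dimethyl)silyl]oxy}-4-methylhex-3-en-1-yl](iodo)zinc | CC(C)(C)[Si](C)(C)OCC/C(C)=C/CC[Zn]I | intermediate (not isolated)
24 | 4-[(3E)-6-{[tert-butyl(dimethyl)silyl]oxy}-4-methylhex-3-en-1-yl]furan-2(5H)-one | CC(C)(C)[Si](C)(C)OCC/C(C)=C/CCC1=CC(=O)OC1 | intermediate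
25 | 4-[(3E)-6-hydroxy-4-methylhex-3-en-1-yl]furan-2(5H)-one | OCC/C(C)=C/CCC1=CC(=O)OC1 | intermediate
26 | 4-[(3E)-6-iodo-4-methylhex-3-en-1-yl]furan-2(5H)-one | ICC/C(C)=C/CCC1=CC(=O)OC1 | intermediate
27 | iodo[(3E)-3-methyl-6-(5-oxo-2,5-dihydrofuran-3-yl)hex-3-en-1-yl]zinc | I[Zn]CC/C(C)=C/CCC1=CC(=O)OC1 | intermediate (not isolated)
28 | 4-{(3E,7E)-4,8-dimethyl-10-[(1R,6R)-1,2,6-trimethylcyclohex-2-en-1-yl]deca-3,7-dien-1-yl}furan-2(5H)-one | CC1=CCC[C@@H](C)[C@@]1(C)CC/C(C)=C/CC/C(C)=C/CCC1=CC(=O)OC1 | target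

**Step count and risks**

Total: 14 steps. Longest linear sequence: 9 steps (steps 1 to 8, then step 14); the side-chain branch is steps 9 to 13.

Steps most likely to fail:

1. Step 2. The sluggish homopropargylic halide may lose hydrogen halide to the enyne, and the enolate of 5 may add to the enone of a second molecule faster than it is alkylated. Fallback: the side chain is attached before the ring exists. From 1, alkylation with 6 (K2CO3, NaI, acetone, reflux) should give prop-2-en-1-yl 2-acetyl-6-(trimethylsilyl)hex-5-ynoate F1. F1 and 2 under the amine and acid conditions of step 1 should pass through the Michael adduct prop-2-en-1-yl 2-acetyl-2-[(2R)-4-oxobutan-2-yl]-6-(trimethylsilyl)hex-5-ynoate F2 and the aldol adduct prop-2-en-1-yl (6R)-4-hydroxy-6-methyl-2-oxo-1-[4-(trimethylsilyl)but-3-yn-1-yl]cyclohexane-1-carboxylate F3 and come back to the route at 7.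

2. Step 14. Zinc insertion next to the unsaturated lactone may reduce or open it, and the alkylzinc may transmetalate slowly and undergo β-hydride elimination. Fallback: the roles of the partners are reversed, so that the lactone-bearing piece is the electrophile. From 16, iodine–lithium exchange (t-BuLi, Et2O, −78 °C) should give {(1E)-2-methyl-4-[(1R,6R)-1,2,6-trimethylcyclohex-2-en-1-yl]but-1-en-1-yl}lithium F6, and ZnBr2 should convert it to bromo{(1E)-2-methyl-4-[(1R,6R)-1,2,6-trimethylcyclohex-2-en-1-yl]but-1-en-1-yl}zinc F7. Palladium-catalysed coupling of F7 with the unactivated alkyl iodide 26 (Pd2(dba)3, P(c-C5H9)3, N-methylimidazole, THF/NMP, 80 °C) comes back to the route at 28.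

3. Step 4. Proton transfer or γ-deprotonation, O-methylation, or incomplete facial discrimination in the enolate alkylation would erode yield or the configuration of the quaternary centre. Fallback: the methyl carbon is delivered as a carbenoid to a silyl enol ether and released by cyclopropane opening. From 8, dienolate 9 is trapped with Me3SiCl to give {[(3R)-3-methyl-2-[4-(trimethylsilyl)but-3-yn-1-yl]cyclohexa-1,5-dien-1-yl]oxy}trimethylsilane F4. Simmons–Smith cyclopropanation (Et2Zn, CH2I2, CH2Cl2, 0 °C) of the electron-rich enol ether double bond, on the face opposite the ring methyl, should give trimethyl{[(1S,5R,6S)-5-methyl-6-[4-(trimethylsilyl)but-3-yn-1-yl]bicyclo[4.1.0]hept-2-en-1-yl]oxy}silane F5. Acid methanolysis (p-TsOH, MeOH, rt) opens the external cyclopropane bond to the α-methyl ketone and comes back to the route at 10.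

**Further compounds**

F1 | step 2 | prop-2-en-1-yl 2-acetyl-6-(trimethylsilyl)hex-5-ynoate | CC(=O)C(CCC#C[Si](C)(C)C)C(=O)OCC=C
F2 | step 2 | prop-2-en-1-yl 2-acetyl-2-[(2R)-4-oxobutan-2-yl]-6-(trimethylsilyl)hex-5-ynoate | CC(=O)C(CCC#C[Si](C)(C)C)(C(=O)OCC=C)[C@H](C)CC=O
F3 | step 2 | prop-2-en-1-yl (6R)-4-hydroxy-6-methyl-2-oxo-1-[4-(trimethylsilyl)but-3-yn-1-yl]cyclohexane-1-carboxylate | C[C@@H]1CC(O)CC(=O)C1(CCC#C[Si](C)(C)C)C(=O)OCC=C
F4 | step 4 | {[(3R)-3-methyl-2-[4-(trimethylsilyl)but-3-yn-1-yl]cyclohexa-1,5-dien-1-yl]oxy}trimethylsilane | C[C@@H]1CC=CC(O[Si](C)(C)C)=C1CCC#C[Si](C)(C)C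
F5 | step 4 | trimethyl{[(1S,5R,6S)-5-methyl-6-[4-(trimethylsilyl)but-3-yn-1-yl]bicyclo[4.1.0]hept-2-en-1-yl]oxy}silane | C[Si](C)(C)O[C@@]12C=CC[C@@H](C)[C@@]1(C2)CCC#C[Si](C)(C)C
F6 | step 14 | {(1E)-2-methyl-4-[(1R,6R)-1,2,6-trimethylcyclohex-2-en-1-yl]but-1-en-1-yl}lithium | CC1=CCC[C@@H](C)[C@@]1(C)CC/C(C)=C/[Li]
F7 | step 14 | bromo{(1E)-2-methyl-4-[(1R,6R)-1,2,6-trimethylcyclohex-2-en-1-yl]but-1-en-1-yl}zinc | CC1=CCC[C@@H](C)[C@@]1(C)CC/C(C)=C/[Zn]Br
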